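## Structural features

The target is a bis-isoflavan. An upper 7-hydroxychroman (benzo ring A, pyran ring C) carries a 2,3-dihydroxy-4-methoxyphenyl group (ring B) at C3 and a central benzene ring D at C4. Ring D is also the 3-aryl substituent of a lower 7-hydroxychroman (benzo ring E, pyran ring F). Ring D is tetrasubstituted: D1 (bonded to C4), D2 (OMe) and D6 (bonded to C3″) are contiguous, and the D4 hydroxyl is para to D1, so C4 sits between two ortho substituents. There are three stereocentres: C3 (R) and C4 (S) are adjacent and trans on ring C, and C3″ (R) is separated from C4 only by the D1–D6 edge of ring D. Five free phenols, two of them an oxidation-prone catechol in ring B, must be kept distinct from two methyl ethers, and C4 is a doubly benzylic, donor-rich carbon whose oxygenated precursors ionise easily. The real difficulty is twofold. First, three neighbouring positions of a phloroglucinol-type ring must carry two different carbon groups and a methoxy group, and electrophilic substitution cannot choose between D1, D3 and D5. Second, the C3–C4 bond must be made at a carbon shielded by a 2,6-disubstituted aryl group with control of both configurations. The key step uses the D2(OMe)–D1–D6 triad: it is the pattern left when a 3-methoxyaryne inserts into the CH2–C(=O) bond of an aroylacetate, placing the ring A ketone (future C4) on D1 and an enolisable CH2CO2Et (future C3″) on D6.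

## Logic of the disconnections

36 to 35: the five phenolic O–H bonds are traced to O–benzyl bonds. Benzyl ethers are orthogonal to the two methyl ethers and fall together in one hydrogenolysis. The forward step is safe because C4 carries no heteroatom and neither pyran C–O bond is benzylic.

35 to 34 to 33: the O1–C2 ether bond is cut and C2 is raised to the carboxyl level. As a lactone, C3 becomes the α-carbon of an arylacetic unit, which opens C3–C4 to enolate chemistry and makes C3 adjustable. The forward steps need a hydride reduction that leaves the trans relationship intact and an O-alkylation of the ring A phenol at a primary carbon.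

33 to 25 and 29: C3–C4 and the acyl O1–C2 bond are cut together. C4 is the methide carbon of an ortho-quinone methide once the ring A phenol is free, and 29 can be a catalyst-bound chiral enolate. This separates ring B, as one simple acid, from a fragment holding rings A, D, E and F. The forward step must fix C4 on a hindered acceptor in the presence of C3″; C3 is then relaxed to trans by equilibration.

25 to 24 to 23 to 22: the C4–S bond, the C4–H bond and the acetal on the ring A oxygen are removed in turn, returning C4 to the ketone level. The ketone is inert during the steps that build the lower chroman. The acetal is removed before the reduction because the hydroxy carbinol would ionise under acid.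

22 to 21 to 20 to 15 and 19: the aryl C–O bond of ring F and the C3″–C4″ bond are cut. C3″ is α to a carboxyl in the arylacetic series, so an auxiliary-controlled benzylation sets this isolated centre in a predictable sense. The aryl bromide of 19 serves the ring closure and also keeps the benzylic bromide from being a labile 2,4-dialkoxybenzyl halide. The forward steps must leave the diaryl ketone untouched under enolate, borohydride and palladium conditions.

15 to 13 to 12: the N-acyl bond and the ester are interconverted; no skeletal change.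

12 to 4 and 9 (key): D6–CH2 and D1–C(=O) are cut in one operation. The ortho-acyl arylacetate is the retron of aryne insertion into a β-ketoester, and the positions of both new bonds relative to OMe are set by the polarisation of the aryne, not by arene nucleophilicity. The connectivity of 4, 9 and 12 is self-consistent: silicon lies between OMe and OTf in 4 with the benzyloxy group para to silicon, so the acyl group of 12 ends ortho to OMe and para to OBn, as ring D requires. No structural correction is needed. The forward step demands attack at the aryne carbon remote from OMe, C-arylation of the enolate and clean fragmentation.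

4 to 3 to 1: the O–benzyl bond and then the ring C–O bond para to silicon are cut. The oxygen is introduced by sterically controlled C–H borylation at the only position of 1 with no ortho neighbour. This replaces directed lithiation of a 3,5-dialkoxyphenyl carbamate, where both positions flanking the directing group are doubly activated and a benzylic ether can itself be metalated. The silyl triflate must survive fluoride-free borylation, oxidation and alkylation.

9 to 7 to 6 to 5 and 8: one C–C bond (Claisen) and two O-alkyl bonds are cut. The chelated 2-hydroxyl of 5 allows the two oxygens to be protected differently.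

19 to 18 to 17 to 16: functional group changes at the benzylic carbon and one O-benzyl bond.

29 to 28 to 27 to 26: the acid is traced through the nitrile to the aldehyde (one-carbon homologation) and two O-benzyl bonds.

## Other disconnections considered

Alternative 1: Ring D is made last by cutting D3–D4, D1–D2 and D4–D5. A cyclobutenone A2 bearing the upper chroman on its C2 and the lower chroman on its C3 is heated with methoxyacetylene A3. Electrocyclic opening to a vinylketene, [2+2] addition of the ynol ether, a second 4π opening and 6π closure would give phenol A1 (Danheiser benzannulation).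
- In its favour: the substitution pattern of ring D follows from the mechanism, so on regiocontrol it is the equal of the chosen plan. The D4 hydroxyl is formed free and so is distinguished from the benzyl ethers without a protecting step, which is better than the chosen plan. All three stereocentres are in place beforehand, so the key step itself carries no stereochemical risk, which is also better.
- Against it here: A2 must carry two sp3 stereocentres directly on the two sp2 carbons of a strained enone. The C3″–H bond is vinylogously acidic and the C4–H bond is allylic to the vinylketene, so both are exposed to enolisation or hydrogen shifts during thermolysis. The usual ketene–alkyne entry to A2 would need an unsymmetrical alkyne bearing both chromans and would meet its own regiochemical problem. A3 is volatile and unstable.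
- Comparison: structurally the alternative assembles ring D from acyclic carbons, while the chosen plan edits a preformed arene. Mechanistically it is a neutral pericyclic cascade against a fluoride-triggered polar insertion. The union is short, but both chromans must be finished first with carbon handles and C4 must already be a stereocentre, so the overall count should exceed that of the chosen route.

Alternative 2: C3–C4 and O1–C2 are cut. Sulfone A5 releases an ortho-quinone methide with base, and the isothiourea-bound enolate of the ring B arylacetic acid adds at C4 with lactonisation to give A4.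
- In its favour: ring C and both adjacent stereocentres come from one convergent catalytic step. On this point it is the equal of the chosen plan, which uses the same union at step 21 (A4 is 33 and A5 is 25).
- Against it as the strategic step: it leaves open how the ring D array of A5 is reached. Attaching the benzhydryl carbon to a ring D that already carries the lower chroman, by arylmetal or Friedel–Crafts chemistry, meets the D1/D3/D5 ambiguity. A plan that counts on the trans lactone forming directly is also exposed, because the endo-type topology usual for ammonium enolates and quinone methides points to the cis lactone first.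
- Comparison: structurally it addresses the upper chroman while the chosen key step addresses ring D, so the two complement each other. Mechanistically it is Lewis-base-catalysed Michael addition–lactonisation against aryne insertion. The downstream count is the same; the difference lies upstream, where the aryne route reaches A5 in fewer steps.

Alternative 3: C4–C4a is cut. Carbinol A7, with C3 already set and a 3-benzyloxyphenyl ether on the C2 oxygen, is ionised with BF3·OEt2. The ether ring attacks para to its benzyloxy group and closes ring C to give A6.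
- In its favour: C4 follows from C3 by substrate control without a chiral catalyst, which is more predictable than a catalyst-controlled addition to a hindered acceptor and on that point better. The chroman is formed directly at the ether oxidation level, saving the lactone reduction and Mitsunobu closure, so it is two steps better after ring closure.
- Against it here: the C4 cation has a neighbouring C3–H that can shift to give a ring B-stabilised cation or be lost to a stilbene, which endangers C3. The ortho-benzyloxy oxygen of ring B can trap the cation in a five-membered ring with loss of benzyl. The nucleophilic ring can also attack ortho to its benzyloxy group. A7 still needs ring D with the contiguous pattern and a separately made C3 centre.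
- Comparison: structurally it forms the same ring from the other side of C4. Mechanistically it is a cationic SN1 closure against an anionic insertion. It is not shorter overall, because the ring D problem is untouched.

Key step: step 6

Remark: the enolate/quinone methide union of step 21 is assumed to follow the endo-type [4+2] topology usual for this reaction class (cis lactone first); the catalyst enantiomer and the C3 equilibration are chosen on that basis.

## Steps

Step 1
Reactants: 1 3-methoxy-2-(trimethylsilyl)phenyl trifluoromethanesulfonate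
Product: 3 5-hydroxy-3-methoxy-2-(trimethylsilyl)phenyl trifluoromethanesulfonate, via arylboronate 2 (not isolated)
Conditions: [Ir(OMe)(cod)]2 (cat.), 4,4′-di-tert-butyl-2,2′-bipyridine, B2pin2, THF, 60 °C; then NaBO3·4H2O, THF/H2O, rt
Reagents that add atoms: sodium perborate, [Na+].[O-]OB=O
Why: Iridium-catalysed C–H borylation is sterically governed and only C5 of 1 has no ortho substituent, so boron should enter para to silicon while the triflate and the C–Si bond are left alone. Perborate then oxidises C–B to C–OH (boronate oxidation) under fluoride-free, near-neutral conditions.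

Step 2
Reactants: 3 5-hydroxy-3-methoxy-2-(trimethylsilyl)phenyl trifluoromethanesulfonate
Product: 4 5-(benzyloxy)-3-methoxy-2-(trimethylsilyl)phenyl trifluoromethanesulfonate
Conditions: BnBr, K2CO3, acetone, rt
Reagents that add atoms: benzyl bromide, BrCc1ccccc1
Why: Williamson etherification of the phenol; carbonate in acetone supplies neither fluoride nor alkoxide, so the silyl/triflate pair should survive.

Step 3
Reactants: 5 2,4-dihydroxyacetophenone
Product: 6 1-[4-(benzyloxy)-2-hydroxyphenyl]ethanone
Conditions: BnBr (1.05 equiv), K2CO3, acetone, reflux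
Reagents that add atoms: benzyl bromide, BrCc1ccccc1
Why: Williamson etherification; the 2-hydroxyl is held in a hydrogen bond to the acetyl group, so one equivalent of halide should alkylate the 4-hydroxyl selectively.

Step 4
Reactants: 6 1-[4-(benzyloxy)-2-hydroxyphenyl]ethanone
Product: 7 1-[4-(benzyloxy)-2-(methoxymethoxy)phenyl]ethanone
Conditions: NaH, DMF, 0 °C; MOMCl, 0 °C to rt
Reagents that add atoms: chloromethyl methyl ether, COCCl
Why: Full deprotonation breaks the chelate and the phenoxide is alkylated (Williamson-type acetal formation). The methoxymethyl group is the single acid-labile group, placed on the oxygen that later becomes the quinone methide oxygen.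

Step 5
Reactants: 7 1-[4-(benzyloxy)-2-(methoxymethoxy)phenyl]ethanone; 8 diethyl carbonate
Product: 9 ethyl 3-[4-(benzyloxy)-2-(methoxymethoxy)phenyl]-3-oxopropanoate
Conditions: NaH, 8 (excess), toluene, 100 °C; then aq. NH4Cl
Reagents that add atoms: none
Why: Crossed Claisen condensation of the methyl ketone enolate with the non-enolisable carbonate, driven by formation of the stabilised β-ketoester enolate.

Step 6
Reactants: 4 5-(benzyloxy)-3-methoxy-2-(trimethylsilyl)phenyl trifluoromethanesulfonate; 9 ethyl 3-[4-(benzyloxy)-2-(methoxymethoxy)phenyl]-3-oxopropanoate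
Product: 12 ethyl 2-{5-(benzyloxy)-2-[4-(benzyloxy)-2-(methoxymethoxy)benzoyl]-3-methoxyphenyl}acetate, via aryne 10 (not isolated), via benzocyclobutenoxide 11 (not isolated)
Conditions: CsF (2.5 equiv), 4 (1.25 equiv), MeCN, 80 °C
Reagents that add atoms: none
Why: Fluoride attacks silicon of 4 and triflate leaves to give aryne 10; the cesium enolate of 9 adds through carbon to the aryne carbon remote from the methoxy group, because the inductively withdrawing OMe polarises the strained triple bond and stabilises the aryl anion developing next to it. That aryl anion, ortho to OMe, adds to the ring A ketone in a 4-exo-trig closure to give the transient benzocyclobutenoxide 11, and retro-aldol-type cleavage of the former CH–C(=O) bond relieves the strain and leaves an ester enolate that is protonated to 12. The closest known reaction type is the acyl-alkylation of arynes with β-ketoesters from 2-silylaryl triflates and CsF, which covers aroylacetates and 3,5-dialkoxyarynes. No ring of the target is closed (the four-membered ring is only an intermediate) and no stereocentre is formed. Three selectivities are needed: attack at the correct aryne carbon, secured by the 3-methoxy group while the 5-benzyloxy group, meta to the attacked carbon, should not oppose it; C- rather than O-arylation, favoured by the weakly coordinated cesium enolate in MeCN; and a single insertion, favoured because the arylacetate product is far less acidic than 9. The acetal, the benzyl ethers and the ester are inert to anhydrous fluoride at this temperature.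

Step 7
Reactants: 12 ethyl 2-{5-(benzyloxy)-2-[4-(benzyloxy)-2-(methoxymethoxy)benzoyl]-3-methoxyphenyl}acetate
Product: 13 2-{5-(benzyloxy)-2-[4-(benzyloxy)-2-(methoxymethoxy)benzoyl]-3-methoxyphenyl}acetic acid
Conditions: LiOH·H2O, THF/MeOH/H2O, rt; then 1 M HCl, 0 °C, to pH 4
Reagents that add atoms: lithium hydroxide, [Li+].[OH-]
Why: Ester saponification; the diaryl ketone has no α-hydrogen and the acetal is base-stable, and the cold, mild acidification spares the acetal.

Step 8
Reactants: 13 2-{5-(benzyloxy)-2-[4-(benzyloxy)-2-(methoxymethoxy)benzoyl]-3-methoxyphenyl}acetic acid; 14 (R)-4-benzyl-1,3-oxazolidin-2-one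
Product: 15 (4R)-4-benzyl-3-(2-{5-(benzyloxy)-2-[4-(benzyloxy)-2-(methoxymethoxy)benzoyl]-3-methoxyphenyl}acetyl)-1,3-oxazolidin-2-one
Conditions: t-BuCOCl, Et3N, THF, −20 °C; then 14, LiCl, rt
Reagents that add atoms: none
Why: N-acylation of the oxazolidinone through the mixed pivalic anhydride; the hindered pivaloyl carbonyl directs attack to the arylacetyl carbonyl. The (R)-auxiliary is chosen because the next step must deliver (R) at the future C3″.

Step 9
Reactants: 16 2-bromo-4-hydroxybenzaldehyde
Product: 17 4-(benzyloxy)-2-bromobenzaldehyde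
Conditions: BnBr, K2CO3, DMF, rt
Reagents that add atoms: benzyl bromide, BrCc1ccccc1
Why: Williamson etherification of the only phenol.

Step 10
Reactants: 17 4-(benzyloxy)-2-bromobenzaldehyde
Product: 18 [4-(benzyloxy)-2-bromophenyl]methanol
Conditions: NaBH4, MeOH/THF, 0 °C
Reagents that add atoms: none
Why: Borohydride reduction of the aldehyde; the aryl bromide and benzyl ether are inert.

Step 11
Reactants: 18 [4-(benzyloxy)-2-bromophenyl]methanol
Product: 19 4-(benzyloxy)-2-bromo-1-(bromomethyl)benzene
Conditions: PBr3, CH2Cl2, 0 °C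
Reagents that add atoms: phosphorus tribromide, BrP(Br)Br
Why: Conversion of the benzylic alcohol to the bromide via the phosphite ester (SN2); the ortho bromine tempers the ionisation of this para-alkoxybenzyl halide so that it can be handled.

Step 12
Reactants: 15 (4R)-4-benzyl-3-(2-{5-(benzyloxy)-2-[4-(benzyloxy)-2-(methoxymethoxy)benzoyl]-3-methoxyphenyl}acetyl)-1,3-oxazolidin-2-one; 19 4-(benzyloxy)-2-bromo-1-(bromomethyl)benzene
Product: 20 (4R)-4-benzyl-3-[(2R)-2-{5-(benzyloxy)-2-[4-(benzyloxy)-2-(methoxymethoxy)benzoyl]-3-methoxyphenyl}-3-[4-(benzyloxy)-2-bromophenyl]propanoyl]-1,3-oxazolidin-2-one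
Conditions: NaN(SiMe3)2, THF, −78 °C; then 19, −78 to −40 °C
Reagents that add atoms: none
Why: Evans alkylation: the chelated (Z)-sodium enolate is attacked by the benzylic bromide on the face opposite the auxiliary benzyl group, which with the (R)-auxiliary gives the (R) centre (future C3″). The diaryl ketone has no α-hydrogen and attack of the enolate on it would need a four-membered ring, so it should remain a spectator.

Step 13
Reactants: 20 (4R)-4-benzyl-3-[(2R)-2-{5-(benzyloxy)-2-[4-(benzyloxy)-2-(methoxymethoxy)benzoyl]-3-methoxyphenyl}-3-[4-(benzyloxy)-2-bromophenyl]propanoyl]-1,3-oxazolidin-2-one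
Product: 21 {4-(benzyloxy)-2-[(2R)-1-[4-(benzyloxy)-2-bromophenyl]-3-hydroxypropan-2-yl]-6-methoxyphenyl}[4-(benzyloxy)-2-(methoxymethoxy)phenyl]methanone
Conditions: LiBH4, MeOH (1 equiv), THF, 0 °C
Reagents that add atoms: none
Why: Reductive cleavage of the N-acyloxazolidinone; the exocyclic imide carbonyl is far more electrophilic than the twisted diaryl ketone, which has three ortho substituents and alkoxy donors on both rings. The stereocentre is not enolisable after reduction and 14 is recovered.

Step 14
Reactants: 21 {4-(benzyloxy)-2-[(2R)-1-[4-(benzyloxy)-2-bromophenyl]-3-hydroxypropan-2-yl]-6-methoxyphenyl}[4-(benzyloxy)-2-(methoxymethoxy)phenyl]methanone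
Product: 22 {4-(benzyloxy)-2-[(3R)-7-(benzyloxy)chroman-3-yl]-6-methoxyphenyl}[4-(benzyloxy)-2-(methoxymethoxy)phenyl]methanone
Conditions: Pd(OAc)2 (5 mol %), 2-(di-tert-butylphosphino)-1,1′-binaphthyl, Cs2CO3, toluene, 70 °C
Reagents that add atoms: none
Why: Intramolecular Buchwald–Hartwig C–O coupling of the primary alcohol with the aryl bromide; reductive elimination from a seven-membered palladacycle closes ring F, and the bulky electron-rich phosphine disfavours β-hydride elimination. C3″ is not involved.

Step 15
Reactants: 22 {4-(benzyloxy)-2-[(3R)-7-(benzyloxy)chroman-3-yl]-6-methoxyphenyl}[4-(benzyloxy)-2-(methoxymethoxy)phenyl]methanone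
Product: 23 {4-(benzyloxy)-2-[(3R)-7-(benzyloxy)chroman-3-yl]-6-methoxyphenyl}[4-(benzyloxy)-2-hydroxyphenyl]methanone
Conditions: HCl, MeOH/THF, 45 °C
Reagents that add atoms: none
Why: Acid-catalysed acetal cleavage assisted by the ortho carbonyl; aryl benzyl and methyl ethers, the chroman and the ketone are stable. It is done at the ketone stage because the later carbinol would ionise in acid.

Step 16
Reactants: 23 {4-(benzyloxy)-2-[(3R)-7-(benzyloxy)chroman-3-yl]-6-methoxyphenyl}[4-(benzyloxy)-2-hydroxyphenyl]methanone
Product: 24 5-(benzyloxy)-2-[{4-(benzyloxy)-2-[(3R)-7-(benzyloxy)chroman-3-yl]-6-methoxyphenyl}(hydroxy)methyl]phenol (both epimers at the carbinol carbon)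
Conditions: LiAlH4, THF, 0 °C to rt; aq. potassium sodium tartrate work-up
Reagents that add atoms: none
Why: Hydride reduction of the ketone through the aluminium phenoxide chelate; both carbinol epimers are acceptable because C4 becomes trigonal again in step 21.

Step 17
Reactants: 24 5-(benzyloxy)-2-[{4-(benzyloxy)-2-[(3R)-7-(benzyloxy)chroman-3-yl]-6-methoxyphenyl}(hydroxy)methyl]phenol
Product: 25 5-(benzyloxy)-2-[{4-(benzyloxy)-2-[(3R)-7-(benzyloxy)chroman-3-yl]-6-methoxyphenyl}(4-methylbenzenesulfonyl)methyl]phenol (both epimers at the sulfonyl carbon)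
Conditions: TolSO2Na, p-TsOH·H2O, CH2Cl2/H2O, rt
Reagents that add atoms: sodium p-toluenesulfinate, [Na+].Cc1ccc(cc1)S([O-])=O
Why: SN1 substitution: acid ionises the doubly aryl-stabilised carbinol and sulfinate captures the cation at sulfur to give the sulfone, a storable quinone methide precursor. Excess sulfinate suppresses self-condensation.

Step 18
Reactants: 26 2,3-dihydroxy-4-methoxybenzaldehyde
Product: 27 2,3-bis(benzyloxy)-4-methoxybenzaldehyde
Conditions: BnBr (2.5 equiv), K2CO3, DMF, 60 °C
Reagents that add atoms: benzyl bromide, BrCc1ccccc1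
Why: Double Williamson etherification; heating overcomes the hydrogen bond of the 2-hydroxyl to the aldehyde.

Step 19
Reactants: 27 2,3-bis(benzyloxy)-4-methoxybenzaldehyde
Product: 28 2-[2,3-bis(benzyloxy)-4-methoxyphenyl]acetonitrile
Conditions: TosMIC, KOt-Bu, DME, −40 °C; then MeOH, reflux
Reagents that add atoms: p-toluenesulfonylmethyl isocyanide, Cc1ccc(cc1)S(=O)(=O)C[N+]#[C-]
Why: Van Leusen reductive cyanation: the isocyanide anion adds to the aldehyde, the oxazoline loses sulfinate, and methanol removes the formyl group to give the one-carbon-homologated nitrile.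

Step 20
Reactants: 28 2-[2,3-bis(benzyloxy)-4-methoxyphenyl]acetonitrile
Product: 29 2-[2,3-bis(benzyloxy)-4-methoxyphenyl]acetic acid
Conditions: KOH, EtOH/H2O, reflux; then aq. HCl
Reagents that add atoms: potassium hydroxide, [K+].[OH-]; water, O
Why: Basic nitrile hydrolysis; benzyl and methyl aryl ethers are stable to hot alkali.

Step 21
Reactants: 25 5-(benzyloxy)-2-[{4-(benzyloxy)-2-[(3R)-7-(benzyloxy)chroman-3-yl]-6-methoxyphenyl}(4-methylbenzenesulfonyl)methyl]phenol; 29 2-[2,3-bis(benzyloxy)-4-methoxyphenyl]acetic acid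
Product: 33 (3R,4S)-7-(benzyloxy)-4-{4-(benzyloxy)-2-[(3R)-7-(benzyloxy)chroman-3-yl]-6-methoxyphenyl}-3-[2,3-bis(benzyloxy)-4-methoxyphenyl]chroman-2-one, via mixed anhydride 30 (not isolated), via quinone methide 31 (not isolated), via cis-lactone 32 (not isolated)
Conditions: 29, t-BuCOCl, i-Pr2NEt, CH2Cl2, 0 °C; then 25, (S)-benzotetramisole (20 mol %), Cs2CO3, rt; then DBU, rt
Reagents that add atoms: none
Why: Isothiourea-catalysed Michael addition–lactonisation (formal [4+2]) of an ammonium enolate with an ortho-quinone methide: 29 is activated as 30 and acylates the catalyst, deprotonation gives the (Z)-enolate held coplanar by the O···S contact, and Cs2CO3 releases 31 from 25 by loss of sulfinate. With (S)-benzotetramisole the phenyl group blocks one enolate face so that C3 should form as (S), and the endo-type approach places ring B cis to ring D, which fixes C4 as (S) and gives 32 after the phenoxide lactonises and frees the catalyst. DBU then epimerises the acidic C3 centre to the more stable trans lactone 33 (3R,4S) without touching C4.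

Step 22
Reactants: 33 (3R,4S)-7-(benzyloxy)-4-{4-(benzyloxy)-2-[(3R)-7-(benzyloxy)chroman-3-yl]-6-methoxyphenyl}-3-[2,3-bis(benzyloxy)-4-methoxyphenyl]chroman-2-one
Product: 34 5-(benzyloxy)-2-[(1S,2R)-1-{4-(benzyloxy)-2-[(3R)-7-(benzyloxy)chroman-3-yl]-6-methoxyphenyl}-2-[2,3-bis(benzyloxy)-4-methoxyphenyl]-3-hydroxypropyl]phenol
Conditions: LiAlH4, THF, −20 to 0 °C
Reagents that add atoms: none
Why: Hydride reduction of the aryl lactone to phenol and primary alcohol, fast at low temperature; any enolisation before reduction returns the trans isomer, which is the stable one.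

Step 23
Reactants: 34 5-(benzyloxy)-2-[(1S,2R)-1-{4-(benzyloxy)-2-[(3R)-7-(benzyloxy)chroman-3-yl]-6-methoxyphenyl}-2-[2,3-bis(benzyloxy)-4-methoxyphenyl]-3-hydroxypropyl]phenol
Product: 35 (3R,4S)-7-(benzyloxy)-4-{4-(benzyloxy)-2-[(3R)-7-(benzyloxy)chroman-3-yl]-6-methoxyphenyl}-3-[2,3-bis(benzyloxy)-4-methoxyphenyl]chroman
Conditions: PPh3, DIAD, THF, 0 °C to rt
Reagents that add atoms: none
Why: Mitsunobu etherification: the phenol displaces the activated primary hydroxyl in a 6-exo-tet closure of ring C; the reacting carbon is not a stereocentre, so C3 and C4 are unchanged.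

Step 24
Reactants: 35 (3R,4S)-7-(benzyloxy)-4-{4-(benzyloxy)-2-[(3R)-7-(benzyloxy)chroman-3-yl]-6-methoxyphenyl}-3-[2,3-bis(benzyloxy)-4-methoxyphenyl]chroman
Product: 36 (3R,4S)-3-(2,3-dihydroxy-4-methoxyphenyl)-4-{4-hydroxy-2-[(3R)-7-hydroxychroman-3-yl]-6-methoxyphenyl}chroman-7-ol
Conditions: H2 (1 atm), Pd/C, THF/MeOH, rt
Reagents that add atoms: none
Why: Hydrogenolysis of the five aryl benzyl ethers; the methyl ethers, the alkyl aryl ether bonds of both chromans and the heteroatom-free C4 are not cleaved.

## Compound list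

1 | 3-methoxy-2-(trimethylsilyl)phenyl trifluoromethanesulfonate | COc1cccc(OS(=O)(=O)C(F)(F)F)c1[Si](C)(C)C | starting material
2 | 3-methoxy-5-(4,4,5,5-tetramethyl-1,3,2-dioxaborolan-2-yl)-2-(trimethylsilyl)phenyl trifluoromethanesulfonate | COc1cc(B2OC(C)(C)C(C)(C)O2)cc(OS(=O)(=O)C(F)(F)F)c1[Si](C)(C)C | intermediate
3 | 5-hydroxy-3-methoxy-2-(trimethylsilyl)phenyl trifluoromethanesulfonate | COc1cc(O)cc(OS(=O)(=O)C(F)(F)F)c1[Si](C)(C)C | intermediate
4 | 5-(benzyloxy)-3-methoxy-2-(trimethylsilyl)phenyl trifluoromethanesulfonate | COc1cc(OCc2ccccc2)cc(OS(=O)(=O)C(F)(F)F)c1[Si](C)(C)C | intermediate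
5 | 2,4-dihydroxyacetophenone | CC(=O)c1ccc(O)cc1O | starting material
6 | 1-[4-(benzyloxy)-2-hydroxyphenyl]ethanone | CC(=O)c1ccc(OCc2ccccc2)cc1O | intermediate
7 | 1-[4-(benzyloxy)-2-(methoxymethoxy)phenyl]ethanone | CC(=O)c1ccc(OCc2ccccc2)cc1OCOC | intermediate
8 | diethyl carbonate | CCOC(=O)OCC | starting material
9 | ethyl 3-[4-(benzyloxy)-2-(methoxymethoxy)phenyl]-3-oxopropanoate | CCOC(=O)CC(=O)c1ccc(OCc2ccccc2)cc1OCOC | intermediate
10 | 5-(benzyloxy)-3-methoxybenzyne | COC1=CC(OCc2ccccc2)=CC#C1 | intermediate
11 | cesium 3-(benzyloxy)-7-[4-(benzyloxy)-2-(methoxymethoxy)phenyl]-8-(ethoxycarbonyl)-5-methoxybicyclo[4.2.0]octa-1,3,5-trien-7-olate | CCOC(=O)C1c2cc(OCc3ccccc3)cc(OC)c2C1([O-])c1ccc(OCc2ccccc2)cc1OCOC.[Cs+] | intermediate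
12 | ethyl 2-{5-(benzyloxy)-2-[4-(benzyloxy)-2-(methoxymethoxy)benzoyl]-3-methoxyphenyl}acetate | CCOC(=O)Cc1cc(OCc2ccccc2)cc(OC)c1C(=O)c1ccc(OCc2ccccc2)cc1OCOC | intermediate
13 | 2-{5-(benzyloxy)-2-[4-(benzyloxy)-2-(methoxymethoxy)benzoyl]-3-methoxyphenyl}acetic acid | OC(=O)Cc1cc(OCc2ccccc2)cc(OC)c1C(=O)c1ccc(OCc2ccccc2)cc1OCOC | intermediate
14 | (R)-4-benzyl-1,3-oxazolidin-2-one | O=C1N[C@H](Cc2ccccc2)CO1 | starting material
15 | (4R)-4-benzyl-3-(2-{5-(benzyloxy)-2-[4-(benzyloxy)-2-(methoxymethoxy)benzoyl]-3-methoxyphenyl}acetyl)-1,3-oxazolidin-2-one | O=C1OC[C@@H](Cc2ccccc2)N1C(=O)Cc1cc(OCc2ccccc2)cc(OC)c1C(=O)c1ccc(OCc2ccccc2)cc1OCOC | intermediate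
16 | 2-bromo-4-hydroxybenzaldehyde | O=Cc1ccc(O)cc1Br | starting material
17 | 4-(benzyloxy)-2-bromobenzaldehyde | O=Cc1ccc(OCc2ccccc2)cc1Br | intermediate
18 | [4-(benzyloxy)-2-bromophenyl]methanol | OCc1ccc(OCc2ccccc2)cc1Br | intermediate
19 | 4-(benzyloxy)-2-bromo-1-(bromomethyl)benzene | BrCc1ccc(OCc2ccccc2)cc1Br | intermediate
20 | (4R)-4-benzyl-3-[(2R)-2-{5-(benzyloxy)-2-[4-(benzyloxy)-2-(methoxymethoxy)benzoyl]-3-methoxyphenyl}-3-[4-(benzyloxy)-2-bromophenyl]propanoyl]-1,3-oxazolidin-2-one | O=C1OC[C@@H](Cc2ccccc2)N1C(=O)[C@H](Cc1ccc(OCc2ccccc2)cc1Br)c1cc(OCc2ccccc2)cc(OC)c1C(=O)c1ccc(OCc2ccccc2)cc1OCOC | intermediate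
21 | {4-(benzyloxy)-2-[(2R)-1-[4-(benzyloxy)-2-bromophenyl]-3-hydroxypropan-2-yl]-6-methoxyphenyl}[4-(benzyloxy)-2-(methoxymethoxy)phenyl]methanone | OC[C@H](Cc1ccc(OCc2ccccc2)cc1Br)c1cc(OCc2ccccc2)cc(OC)c1C(=O)c1ccc(OCc2ccccc2)cc1OCOC | intermediate
22 | {4-(benzyloxy)-2-[(3R)-7-(benzyloxy)chroman-3-yl]-6-methoxyphenyl}[4-(benzyloxy)-2-(methoxymethoxy)phenyl]methanone | COCOc1cc(OCc2ccccc2)ccc1C(=O)c1c(OC)cc(OCc2ccccc2)cc1[C@@H]1COc2cc(OCc3ccccc3)ccc2C1 | intermediate
23 | {4-(benzyloxy)-2-[(3R)-7-(benzyloxy)chroman-3-yl]-6-methoxyphenyl}[4-(benzyloxy)-2-hydroxyphenyl]methanone | Oc1cc(OCc2ccccc2)ccc1C(=O)c1c(OC)cc(OCc2ccccc2)cc1[C@@H]1COc2cc(OCc3ccccc3)ccc2C1 | intermediate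
24 | 5-(benzyloxy)-2-[{4-(benzyloxy)-2-[(3R)-7-(benzyloxy)chroman-3-yl]-6-methoxyphenyl}(hydroxy)methyl]phenol, both epimers at the carbinol carbon | Oc1cc(OCc2ccccc2)ccc1C(O)c1c(OC)cc(OCc2ccccc2)cc1[C@@H]1COc2cc(OCc3ccccc3)ccc2C1 | intermediate
25 | 5-(benzyloxy)-2-[{4-(benzyloxy)-2-[(3R)-7-(benzyloxy)chroman-3-yl]-6-methoxyphenyl}(4-methylbenzenesulfonyl)methyl]phenol, both epimers at the sulfonyl carbon | Cc1ccc(cc1)S(=O)(=O)C(c1ccc(OCc2ccccc2)cc1O)c1c(OC)cc(OCc2ccccc2)cc1[C@@H]1COc2cc(OCc3ccccc3)ccc2C1 | intermediate
26 | 2,3-dihydroxy-4-methoxybenzaldehyde | COc1ccc(C=O)c(O)c1O | starting material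
27 | 2,3-bis(benzyloxy)-4-methoxybenzaldehyde | COc1ccc(C=O)c(OCc2ccccc2)c1OCc1ccccc1 | intermediate
28 | 2-[2,3-bis(benzyloxy)-4-methoxyphenyl]acetonitrile | COc1ccc(CC#N)c(OCc2ccccc2)c1OCc1ccccc1 | intermediate
29 | 2-[2,3-bis(benzyloxy)-4-methoxyphenyl]acetic acid | COc1ccc(CC(O)=O)c(OCc2ccccc2)c1OCc1ccccc1 | intermediate
30 | 2-[2,3-bis(benzyloxy)-4-methoxyphenyl]acetic pivalic anhydride | COc1ccc(CC(=O)OC(=O)C(C)(C)C)c(OCc2ccccc2)c1OCc1ccccc1 | intermediate
31 | 3-(benzyloxy)-6-({4-(benzyloxy)-2-[(3R)-7-(benzyloxy)chroman-3-yl]-6-methoxyphenyl}methylidene)cyclohexa-2,4-dien-1-one | O=C1C=C(OCc2ccccc2)C=CC1=Cc1c(OC)cc(OCc2ccccc2)cc1[C@@H]1COc2cc(OCc3ccccc3)ccc2C1 | intermediate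
32 | (3S,4S)-7-(benzyloxy)-4-{4-(benzyloxy)-2-[(3R)-7-(benzyloxy)chroman-3-yl]-6-methoxyphenyl}-3-[2,3-bis(benzyloxy)-4-methoxyphenyl]chroman-2-one (cis) | COc1ccc([C@H]2C(=O)Oc3cc(OCc4ccccc4)ccc3[C@H]2c2c(OC)cc(OCc3ccccc3)cc2[C@@H]2COc3cc(OCc4ccccc4)ccc3C2)c(OCc2ccccc2)c1OCc1ccccc1 | intermediate
33 | (3R,4S)-7-(benzyloxy)-4-{4-(benzyloxy)-2-[(3R)-7-(benzyloxy)chroman-3-yl]-6-methoxyphenyl}-3-[2,3-bis(benzyloxy)-4-methoxyphenyl]chroman-2-one (trans) | COc1ccc([C@@H]2C(=O)Oc3cc(OCc4ccccc4)ccc3[C@H]2c2c(OC)cc(OCc3ccccc3)cc2[C@@H]2COc3cc(OCc4ccccc4)ccc3C2)c(OCc2ccccc2)c1OCc1ccccc1 | intermediate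
34 | 5-(benzyloxy)-2-[(1S,2R)-1-{4-(benzyloxy)-2-[(3R)-7-(benzyloxy)chroman-3-yl]-6-methoxyphenyl}-2-[2,3-bis(benzyloxy)-4-methoxyphenyl]-3-hydroxypropyl]phenol | COc1ccc([C@H](CO)[C@@H](c2ccc(OCc3ccccc3)cc2O)c2c(OC)cc(OCc3ccccc3)cc2[C@@H]2COc3cc(OCc4ccccc4)ccc3C2)c(OCc2ccccc2)c1OCc1ccccc1 | intermediate
35 | (3R,4S)-7-(benzyloxy)-4-{4-(benzyloxy)-2-[(3R)-7-(benzyloxy)chroman-3-yl]-6-methoxyphenyl}-3-[2,3-bis(benzyloxy)-4-methoxyphenyl]chroman | COc1ccc([C@@H]2COc3cc(OCc4ccccc4)ccc3[C@H]2c2c(OC)cc(OCc3ccccc3)cc2[C@@H]2COc3cc(OCc4ccccc4)ccc3C2)c(OCc2ccccc2)c1OCc1ccccc1 | intermediate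
36 | (3R,4S)-3-(2,3-dihydroxy-4-methoxyphenyl)-4-{4-hydroxy-2-[(3R)-7-hydroxychroman-3-yl]-6-methoxyphenyl}chroman-7-ol (CNP0227211.1) | COc1ccc([C@@H]2COc3cc(O)ccc3[C@H]2c2c(OC)cc(O)cc2[C@@H]2COc3cc(O)ccc3C2)c(O)c1O | target

## Step count and least certain steps

Total: 24 steps (one-pot sequences counted once). Longest linear sequence: 16 steps from 5 (steps 3, 4, 5, 6, 7, 8, 12, 13, 14, 15, 16, 17, 21, 22, 23, 24).

**Step 6 (key step).** The most likely failure is protonation of the aryl anion before it closes onto the hindered, ortho-oxygenated ketone, which would leave simple α-arylation without acyl transfer. Attack at the wrong aryne carbon or O-arylation would give isomeric material that is hard to remove. The fallback sets out from 4 and comes back at 12; it uses silicon and triflate as two fixed handles instead of as an aryne source.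
- Palladium-catalysed coupling of the triflate with the Reformatsky reagent of ethyl bromoacetate (Pd2(dba)3, XPhos, THF) should give ethyl 2-[5-(benzyloxy)-3-methoxy-2-(trimethylsilyl)phenyl]acetate F1.
- Ipso-iododesilylation with ICl in CH2Cl2 should give ethyl 2-[5-(benzyloxy)-2-iodo-3-methoxyphenyl]acetate F2.
- Nozaki–Hiyama–Kishi addition (CrCl2, catalytic NiCl2, DMF) of F2 to 4-(benzyloxy)-2-(methoxymethoxy)benzaldehyde F3, itself one acetal protection from the commercial 2-hydroxy aldehyde, tolerates the ester and its acidic methylene. It should give ethyl 2-{5-(benzyloxy)-2-[[4-(benzyloxy)-2-(methoxymethoxy)phenyl](hydroxy)methyl]-3-methoxyphenyl}acetate F4.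
- F4 is oxidised at once with Dess–Martin periodinane, before it can lactonise, to 12.

**Step 21.** The likely failures are slow addition to the methide carbon between two ortho substituents, acylation of the phenol of 25 before the quinone methide is released, and a facial or topological preference different from the endo model, which would place C4 in the wrong series. If the trans lactone formed directly, the antipodal catalyst would be the first remedy. The fallback changes the approach to a cationic, catalyst-free union and sets out from 24, coming back at 33.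
- 29 is esterified to methyl 2-[2,3-bis(benzyloxy)-4-methoxyphenyl]acetate F5 and converted with LDA and Me3SiCl to its trimethylsilyl ketene acetal F6.
- Catalytic HNTf2 in CH2Cl2 at −78 °C ionises 24 and F6 adds at C4 (Mukaiyama-type SN1 alkylation) to give methyl 3-[4-(benzyloxy)-2-hydroxyphenyl]-3-{4-(benzyloxy)-2-[(3R)-7-(benzyloxy)chroman-3-yl]-6-methoxyphenyl}-2-[2,3-bis(benzyloxy)-4-methoxyphenyl]propanoate F7 as a stereoisomer mixture.
- Acid-catalysed lactonisation and DBU equilibration of C3 should leave two trans lactones, 33 and its (3S,4R) diastereomer F8. These differ in their relation to C3″ and are separated by chromatography, at the cost of half the material.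

**Step 13.** The likely failure is partial reduction of the diaryl ketone, or hemiketal formation between the new alcohol and the ketone, giving mixtures. The fallback sets out from 20 and comes back at 21: LiAlH4 in THF reduces imide and ketone together to (2R)-2-{5-(benzyloxy)-2-[[4-(benzyloxy)-2-(methoxymethoxy)phenyl](hydroxy)methyl]-3-methoxyphenyl}-3-[4-(benzyloxy)-2-bromophenyl]propan-1-ol F9, and MnO2 in CH2Cl2 re-oxidises only the diaryl carbinol, which gives 21.

**Step 1.** The likely failures are borylation next to the methoxy group in competition with C5, and loss of the silyl group or hydrolysis of the triflate during the oxidation. No compound of the route precedes 1, so the fallback sets out from commercial 5-methoxyresorcinol F10 and comes back at 4.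
- Monobenzylation gives 3-(benzyloxy)-5-methoxyphenol F11.
- Isopropyl isocyanate gives 3-(benzyloxy)-5-methoxyphenyl isopropylcarbamate F12.
- N-silylation, carbamate-directed ortho-lithiation (n-BuLi, TMEDA, −78 °C) and Me3SiCl give 5-(benzyloxy)-3-methoxy-2-(trimethylsilyl)phenyl isopropylcarbamate F13.
- Cleavage with DBU/Et2NH and triflation with PhNTf2 give 4.
- Its own weakness is competition between the two positions flanking the carbamate, so the isomers would have to be separated; this is why it is the fallback and not the route.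

## Further compounds

F1 | step 6 | ethyl 2-[5-(benzyloxy)-3-methoxy-2-(trimethylsilyl)phenyl]acetate | CCOC(=O)Cc1cc(OCc2ccccc2)cc(OC)c1[Si](C)(C)C
F2 | step 6 | ethyl 2-[5-(benzyloxy)-2-iodo-3-methoxyphenyl]acetate | CCOC(=O)Cc1cc(OCc2ccccc2)cc(OC)c1I
F3 | step 6 | 4-(benzyloxy)-2-(methoxymethoxy)benzaldehyde | COCOc1cc(OCc2ccccc2)ccc1C=O
F4 | step 6 | ethyl 2-{5-(benzyloxy)-2-[[4-(benzyloxy)-2-(methoxymethoxy)phenyl](hydroxy)methyl]-3-methoxyphenyl}acetate | CCOC(=O)Cc1cc(OCc2ccccc2)cc(OC)c1C(O)c1ccc(OCc2ccccc2)cc1OCOC
F5 | step 21 | methyl 2-[2,3-bis(benzyloxy)-4-methoxyphenyl]acetate | COC(=O)Cc1ccc(OC)c(OCc2ccccc2)c1OCc1ccccc1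
F6 | step 21 | {2-[2,3-bis(benzyloxy)-4-methoxyphenyl]-1-methoxyethenoxy}trimethylsilane | COC(O[Si](C)(C)C)=Cc1ccc(OC)c(OCc2ccccc2)c1OCc1ccccc1
F7 | step 21 | methyl 3-[4-(benzyloxy)-2-hydroxyphenyl]-3-{4-(benzyloxy)-2-[(3R)-7-(benzyloxy)chroman-3-yl]-6-methoxyphenyl}-2-[2,3-bis(benzyloxy)-4-methoxyphenyl]propanoate | COC(=O)C(c1ccc(OC)c(OCc2ccccc2)c1OCc1ccccc1)C(c1ccc(OCc2ccccc2)cc1O)c1c(OC)cc(OCc2ccccc2)cc1[C@@H]1COc2cc(OCc3ccccc3)ccc2C1
F8 | step 21 | (3S,4R)-7-(benzyloxy)-4-{4-(benzyloxy)-2-[(3R)-7-(benzyloxy)chroman-3-yl]-6-methoxyphenyl}-3-[2,3-bis(benzyloxy)-4-methoxyphenyl]chroman-2-one | COc1ccc([C@H]2C(=O)Oc3cc(OCc4ccccc4)ccc3[C@@H]2c2c(OC)cc(OCc3ccccc3)cc2[C@@H]2COc3cc(OCc4ccccc4)ccc3C2)c(OCc2ccccc2)c1OCc1ccccc1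
F9 | step 13 | (2R)-2-{5-(benzyloxy)-2-[[4-(benzyloxy)-2-(methoxymethoxy)phenyl](hydroxy)methyl]-3-methoxyphenyl}-3-[4-(benzyloxy)-2-bromophenyl]propan-1-ol | OC[C@H](Cc1ccc(OCc2ccccc2)cc1Br)c1cc(OCc2ccccc2)cc(OC)c1C(O)c1ccc(OCc2ccccc2)cc1OCOC
F10 | step 1 | 5-methoxyresorcinol | COc1cc(O)cc(O)c1
F11 | step 1 | 3-(benzyloxy)-5-methoxyphenol | COc1cc(O)cc(OCc2ccccc2)c1
F12 | step 1 | 3-(benzyloxy)-5-methoxyphenyl isopropylcarbamate | COc1cc(OCc2ccccc2)cc(OC(=O)NC(C)C)c1
F13 | step 1 | 5-(benzyloxy)-3-methoxy-2-(trimethylsilyl)phenyl isopropylcarbamate | COc1cc(OCc2ccccc2)cc(OC(=O)NC(C)C)c1[Si](C)(C)C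
A1 | alternative 1 | (3R,4S)-7-(benzyloxy)-4-{2-[(3R)-7-(benzyloxy)chroman-3-yl]-4-hydroxy-6-methoxyphenyl}-3-[2,3-bis(benzyloxy)-4-methoxyphenyl]chroman | COc1ccc([C@@H]2COc3cc(OCc4ccccc4)ccc3[C@H]2c2c(OC)cc(O)cc2[C@@H]2COc3cc(OCc4ccccc4)ccc3C2)c(OCc2ccccc2)c1OCc1ccccc1
A2 | alternative 1 | 2-{(3R,4S)-7-(benzyloxy)-3-[2,3-bis(benzyloxy)-4-methoxyphenyl]chroman-4-yl}-3-[(3R)-7-(benzyloxy)chroman-3-yl]cyclobut-2-en-1-one | COc1ccc([C@@H]2COc3cc(OCc4ccccc4)ccc3[C@H]2C5=C([C@@H]6COc7cc(OCc8ccccc8)ccc7C6)CC5=O)c(OCc2ccccc2)c1OCc1ccccc1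
A3 | alternative 1 | methoxyacetylene | COC#C
A4 | alternative 2 | (3R,4S)-7-(benzyloxy)-4-{4-(benzyloxy)-2-[(3R)-7-(benzyloxy)chroman-3-yl]-6-methoxyphenyl}-3-[2,3-bis(benzyloxy)-4-methoxyphenyl]chroman-2-one | COc1ccc([C@@H]2C(=O)Oc3cc(OCc4ccccc4)ccc3[C@H]2c2c(OC)cc(OCc3ccccc3)cc2[C@@H]2COc3cc(OCc4ccccc4)ccc3C2)c(OCc2ccccc2)c1OCc1ccccc1
A5 | alternative 2 | 5-(benzyloxy)-2-[{4-(benzyloxy)-2-[(3R)-7-(benzyloxy)chroman-3-yl]-6-methoxyphenyl}(4-methylbenzenesulfonyl)methyl]phenol | Cc1ccc(cc1)S(=O)(=O)C(c1ccc(OCc2ccccc2)cc1O)c1c(OC)cc(OCc2ccccc2)cc1[C@@H]1COc2cc(OCc3ccccc3)ccc2C1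
A6 | alternative 3 | (3R,4S)-7-(benzyloxy)-4-{4-(benzyloxy)-2-[(3R)-7-(benzyloxy)chroman-3-yl]-6-methoxyphenyl}-3-[2,3-bis(benzyloxy)-4-methoxyphenyl]chroman | COc1ccc([C@@H]2COc3cc(OCc4ccccc4)ccc3[C@H]2c2c(OC)cc(OCc3ccccc3)cc2[C@@H]2COc3cc(OCc4ccccc4)ccc3C2)c(OCc2ccccc2)c1OCc1ccccc1
A7 | alternative 3 | (2R)-1-{4-(benzyloxy)-2-[(3R)-7-(benzyloxy)chroman-3-yl]-6-methoxyphenyl}-3-[3-(benzyloxy)phenoxy]-2-[2,3-bis(benzyloxy)-4-methoxyphenyl]propan-1-ol, either carbinol epimer | COc1ccc([C@H](COc2cccc(OCc3ccccc3)c2)C(O)c2c(OC)cc(OCc3ccccc3)cc2[C@@H]2COc3cc(OCc4ccccc4)ccc3C2)c(OCc2ccccc2)c1OCc1ccccc1
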